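**Retrosynthetic overview**

1. The target is a 4→8 biflavanoid: an upper 7,3',4'-trihydroxyflavan-3-ol unit (2R,3S,4S; 2,3-trans-3,4-trans) on C8 of (2R,3S)-afzelechin. Six benzyl ethers are removed last; before that, C3–OH and C2–H are added across the C2=C3 enol ether of a 4-aryl-4H-chromene by hydroboration anti to the C4 aryl group.
2. Key disconnection: ring C of the upper unit is opened at O1–C2 and at C4–C4a. This is a (3+3) cyclocondensation of free resorcinol with a chalcone-type enone whose beta-carbon (future C4) carries C8 of the lower unit and whose carbonyl carbon (future C2) carries catechol ring B.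
3. Enabling feature: upper ring A is a plain resorcinol ring in which C4a is para to the C7 hydroxyl and ortho to O1, so resorcinol itself (its 4- and 6-positions are equivalent) is the 1,3-C,O-bisnucleophile. C4 is benzylic to lower ring A between O1 and O7 and C2 carries ring B, so C2–C3–C4 is a 1,3-diaryl C3 unit whose C4 end is a cation stabilised by the lower phloroglucinol ring.
4. The enone comes from a Claisen–Schmidt condensation of 3,4-bis(benzyloxy)acetophenone with the C8 aldehyde of perbenzylated (+)-afzelechin (C8 bromination, bromine–lithium exchange, DMF).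
5. Ring order: the three rings of the lower unit are bought, upper ring B is attached by the aldol step, and upper rings A and C arrive together in the key step, ring C being the only ring that is closed.

Key step: step 7

Assumption: (+)-afzelechin 1 is bought as the enantiopure chiral-pool source of the lower unit, so its C2 and C3 are carried through untouched.

**Route**

Step 1
Reactants: 1 (+)-afzelechin
Product: 2 5,7,4'-tri-O-benzylafzelechin
Conditions: BnBr (3.3 equiv), K2CO3, DMF, 0 °C → rt
Reagents that add atoms: benzyl bromide, BrCc1ccccc1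
Why: Williamson ether synthesis in which K2CO3 ionises only the three phenols and not the C3 alcohol, so O-benzylation is selective and C2 and C3 are untouched.

Step 2
Reactants: 2 5,7,4'-tri-O-benzylafzelechin
Product: 3 3,5,7,4'-tetra-O-benzylafzelechin
Conditions: NaH, BnBr, n-Bu4NI (cat), DMF, 0 °C → rt
Reagents that add atoms: benzyl bromide, BrCc1ccccc1
Why: Williamson ether synthesis via the sodium alkoxide masks the last O–H of the lower unit, so that the later aryllithium, aldol and borane steps meet no acidic proton there and one hydrogenolysis unmasks everything at the end.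

Step 3
Reactants: 3 3,5,7,4'-tetra-O-benzylafzelechin
Product: 4 8-bromo-3,5,7,4'-tetra-O-benzylafzelechin
Conditions: NBS (1.05 equiv), CH2Cl2, −78 °C → rt
Reagents that add atoms: N-bromosuccinimide, O=C1CCC(=O)N1Br
Why: Electrophilic aromatic bromination, which in 5,7-di-O-benzylflavans is known to go to C8 (between O1 and O7) in preference to C6, with one equivalent at low temperature preventing dibromination.

Step 4
Reactants: 4 8-bromo-3,5,7,4'-tetra-O-benzylafzelechin
Product: 6 8-formyl-3,5,7,4'-tetra-O-benzylafzelechin, via 8-lithio arene 5 (not isolated)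
Conditions: n-BuLi (1.1 equiv), THF, −78 °C; then DMF, −78 → 0 °C; then H2O
Reagents that add atoms: N,N-dimethylformamide, CN(C)C=O
Why: Bromine–lithium exchange followed by Bouveault formylation of the aryllithium with DMF, the lithium hemiaminal protecting the aldehyde from over-addition until aqueous work-up.

Step 5
Reactants: 7 3',4'-dihydroxyacetophenone
Product: 8 3',4'-bis(benzyloxy)acetophenone
Conditions: BnBr (2.3 equiv), K2CO3, DMF, 60 °C
Reagents that add atoms: benzyl bromide, BrCc1ccccc1
Why: Williamson ether synthesis on both catechol hydroxyls, which are the only acidic sites.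

Step 6
Reactants: 6 8-formyl-3,5,7,4'-tetra-O-benzylafzelechin; 8 3',4'-bis(benzyloxy)acetophenone
Product: 9 (E)-enone, 1-[3,4-bis(benzyloxy)phenyl]-3-(tetra-O-benzylafzelechin-8-yl)prop-2-en-1-one
Conditions: KOH (aq), EtOH/THF, rt → 40 °C
Reagents that add atoms: none
Why: Claisen–Schmidt (crossed aldol) condensation between the only enolisable partner 8 and the non-enolisable aldehyde 6, with E1cB loss of water giving the conjugated (E)-enone under thermodynamic control.

Step 7
Reactants: 9 (E)-enone; 10 resorcinol (5 equiv)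
Product: 13 (4S)-2-[3,4-bis(benzyloxy)phenyl]-4-(tetra-O-benzylafzelechin-8-yl)-4H-chromen-7-ol, via Michael adduct 11 (not isolated), via hemiketal 12 (not isolated)
Conditions: (R)-3,3'-bis(2,4,6-triisopropylphenyl)-1,1'-binaphthyl-2,2'-diyl N-triflylphosphoramide (10 mol%), 5 Å MS, CH2Cl2/toluene, −20 °C → rt, argon
Reagents that add atoms: none
Why: Proposed new method: the chiral Brønsted acid protonates the enone carbonyl, giving an ion pair whose positive charge is delocalised from the beta-carbon into lower ring A (O1, O5 and O7 all donate), while its phosphoryl oxygen hydrogen-bonds a resorcinol hydroxyl, so that the 4-position of resorcinol adds to the beta-carbon (conjugate Friedel–Crafts alkylation, C4–C4a bond) and the adjacent phenol oxygen then adds to the ketone and one molecule of water is lost (O1–C2 bond). The closest known reactions are the acid-catalysed cyclocondensation of phenols and naphthols with chalcones to 2,4-diaryl-4H-chromenes and the chiral phosphoric acid-catalysed Friedel–Crafts/cyclisation of phenols with beta,gamma-unsaturated alpha-keto esters; an enantioface-selective version on a chalcone with a simple phenol is the new element. Ring C closes by 6-exo-trig hemiketalisation of the phenol oxygen onto the C2 carbonyl, followed by E1 loss of water from hemiketal 12 to the enol ether. The one new stereocentre, C4, must be S (addition to the Re face of the beta-carbon) and is set by the catalyst, because the lower-unit stereocentres are too remote to bias it, and the antipodal acid is taken if the first run shows the R acid to be mismatched. The step needs 1,4- over 1,2-addition (secured by the cation-stabilising 2,4,6-trioxygenated ring on the beta-carbon), a single carbon site on resorcinol (its 4- and 6-positions are equivalent by symmetry and its 2-position is shielded), mono-alkylation (excess resorcinol) and ring closure by the resorcinol oxygen only (O7 of the lower unit is benzylated).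

Step 8
Reactants: 13 (4S)-2-[3,4-bis(benzyloxy)phenyl]-4-(tetra-O-benzylafzelechin-8-yl)-4H-chromen-7-ol
Product: 15 (2R,3S,4S)-2-[3,4-bis(benzyloxy)phenyl]-4-(tetra-O-benzylafzelechin-8-yl)chromane-3,7-diol, via C3 borane 14 (not isolated)
Conditions: BH3·THF (5 equiv), THF, 0 °C → rt; then NaOH (aq), H2O2, 0 °C → rt
Reagents that add atoms: hydrogen peroxide, OO
Why: Brown hydroboration–oxidation of the cyclic enol ether, in which BH3 adds syn with boron at C3 (beta to O1, remote from the C2 aryl) on the face opposite to the pseudo-axial C4 aryl group and oxidation proceeds with retention, so that the C3–OH ends up trans to the C4 aryl and the new C2–H cis to the C3–OH (2,3-trans-3,4-trans), as known for hydroboration of flav-2-enes.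

Step 9
Reactants: 15 (2R,3S,4S)-2-[3,4-bis(benzyloxy)phenyl]-4-(tetra-O-benzylafzelechin-8-yl)chromane-3,7-diol
Product: 16 target CNP0322555.1
Conditions: H2 (1 atm), Pd(OH)2/C, THF/MeOH, rt
Reagents that add atoms: none
Why: Catalytic hydrogenolysis cleaves all six O-benzyl ethers while the cyclic benzylic C2–O1 ethers and the C4–aryl bonds of flavans are known to survive, and no stereocentre is touched.

**Compound list**

1 | (+)-afzelechin, (2R,3S)-2-(4-hydroxyphenyl)chromane-3,5,7-triol | Oc1ccc(cc1)[C@H]1Oc2cc(O)cc(O)c2C[C@@H]1O | starting material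

2 | (2R,3S)-5,7-bis(benzyloxy)-2-[4-(benzyloxy)phenyl]chroman-3-ol | c1ccccc1COc1ccc(cc1)[C@H]1Oc2cc(OCc3ccccc3)cc(OCc3ccccc3)c2C[C@@H]1O | intermediate

3 | (2R,3S)-3,5,7-tris(benzyloxy)-2-[4-(benzyloxy)phenyl]chromane | c1ccccc1COc1ccc(cc1)[C@H]1Oc2cc(OCc3ccccc3)cc(OCc3ccccc3)c2C[C@@H]1OCc1ccccc1 | intermediate

4 | (2R,3S)-3,5,7-tris(benzyloxy)-2-[4-(benzyloxy)phenyl]-8-bromochromane | c1ccccc1COc1ccc(cc1)[C@H]1Oc2c(Br)c(OCc3ccccc3)cc(OCc3ccccc3)c2C[C@@H]1OCc1ccccc1 | intermediate

5 | {(2R,3S)-3,5,7-tris(benzyloxy)-2-[4-(benzyloxy)phenyl]chroman-8-yl}lithium | c1ccccc1COc1ccc(cc1)[C@H]1Oc2c([Li])c(OCc3ccccc3)cc(OCc3ccccc3)c2C[C@@H]1OCc1ccccc1 | intermediate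

6 | (2R,3S)-3,5,7-tris(benzyloxy)-2-[4-(benzyloxy)phenyl]chromane-8-carbaldehyde | c1ccccc1COc1ccc(cc1)[C@H]1Oc2c(C=O)c(OCc3ccccc3)cc(OCc3ccccc3)c2C[C@@H]1OCc1ccccc1 | intermediate

7 | 1-(3,4-dihydroxyphenyl)ethanone | CC(=O)c1ccc(O)c(O)c1 | starting material

8 | 1-[3,4-bis(benzyloxy)phenyl]ethanone | CC(=O)c1ccc(OCc2ccccc2)c(OCc2ccccc2)c1 | intermediate

9 | (E)-1-[3,4-bis(benzyloxy)phenyl]-3-{(2R,3S)-3,5,7-tris(benzyloxy)-2-[4-(benzyloxy)phenyl]chroman-8-yl}prop-2-en-1-one | c1ccccc1COc1ccc(cc1)[C@H]1Oc2c(/C=C/C(=O)c3ccc(OCc4ccccc4)c(OCc4ccccc4)c3)c(OCc3ccccc3)cc(OCc3ccccc3)c2C[C@@H]1OCc1ccccc1 | intermediate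

10 | resorcinol, benzene-1,3-diol | Oc1cccc(O)c1 | starting material

11 | (3S)-1-[3,4-bis(benzyloxy)phenyl]-3-(2,4-dihydroxyphenyl)-3-{(2R,3S)-3,5,7-tris(benzyloxy)-2-[4-(benzyloxy)phenyl]chroman-8-yl}propan-1-one | c1ccccc1COc1ccc(cc1)[C@H]1Oc2c([C@@H](CC(=O)c3ccc(OCc4ccccc4)c(OCc4ccccc4)c3)c3ccc(O)cc3O)c(OCc3ccccc3)cc(OCc3ccccc3)c2C[C@@H]1OCc1ccccc1 | intermediate

12 | (4S)-2-[3,4-bis(benzyloxy)phenyl]-4-{(2R,3S)-3,5,7-tris(benzyloxy)-2-[4-(benzyloxy)phenyl]chroman-8-yl}chromane-2,7-diol, hemiketal formed as both C2 epimers (C2 left undefined) | c1ccccc1COc1ccc(cc1)[C@H]1Oc2c([C@@H]3c4ccc(O)cc4OC(O)(c4ccc(OCc5ccccc5)c(OCc5ccccc5)c4)C3)c(OCc3ccccc3)cc(OCc3ccccc3)c2C[C@@H]1OCc1ccccc1 | intermediate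

13 | (4S)-2-[3,4-bis(benzyloxy)phenyl]-4-{(2R,3S)-3,5,7-tris(benzyloxy)-2-[4-(benzyloxy)phenyl]chroman-8-yl}-4H-chromen-7-ol | c1ccccc1COc1ccc(cc1)[C@H]1Oc2c([C@@H]3c4ccc(O)cc4OC(c4ccc(OCc5ccccc5)c(OCc5ccccc5)c4)=C3)c(OCc3ccccc3)cc(OCc3ccccc3)c2C[C@@H]1OCc1ccccc1 | intermediate

14 | [(2S,3S,4S)-2-[3,4-bis(benzyloxy)phenyl]-7-hydroxy-4-{(2R,3S)-3,5,7-tris(benzyloxy)-2-[4-(benzyloxy)phenyl]chroman-8-yl}chroman-3-yl]borane, boron trans to both aryl groups (drawn as the monoalkylborane with free phenol) | c1ccccc1COc1ccc(cc1)[C@H]1Oc2c([C@@H]3c4ccc(O)cc4O[C@H](c4ccc(OCc5ccccc5)c(OCc5ccccc5)c4)[C@H]3B)c(OCc3ccccc3)cc(OCc3ccccc3)c2C[C@@H]1OCc1ccccc1 | intermediate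

15 | (2R,3S,4S)-2-[3,4-bis(benzyloxy)phenyl]-4-{(2R,3S)-3,5,7-tris(benzyloxy)-2-[4-(benzyloxy)phenyl]chroman-8-yl}chromane-3,7-diol | c1ccccc1COc1ccc(cc1)[C@H]1Oc2c([C@@H]3c4ccc(O)cc4O[C@H](c4ccc(OCc5ccccc5)c(OCc5ccccc5)c4)[C@H]3O)c(OCc3ccccc3)cc(OCc3ccccc3)c2C[C@@H]1OCc1ccccc1 | intermediate

16 | CNP0322555.1, (2R,3S,4S)-2-(3,4-dihydroxyphenyl)-4-[(2R,3S)-3,5,7-trihydroxy-2-(4-hydroxyphenyl)chroman-8-yl]chromane-3,7-diol | Oc1ccc([C@H]2Oc3c(c(O)cc(O)c3[C@@H]3c4ccc(O)cc4O[C@H](c4ccc(O)c(O)c4)[C@H]3O)C[C@@H]2O)cc1 | target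

**Step count**

Total: 9 steps. Longest linear sequence: 8 steps (steps 1, 2, 3, 4, 6, 7, 8, 9).

**Steps most likely to fail**

Step 7. The chiral acid may discriminate the two faces of the beta-carbon poorly on this bulky substrate. Acid-induced ionisation of the new C4–C8 bond (retro-Friedel–Crafts to a flavylium ion) may also erode the C4 configuration. The fallback sets out from 9 and fixes C4 by a rhodium-catalysed asymmetric conjugate arylation (Hayashi–Miyaura reaction) instead of an acid-catalysed arylation. 4-Bromoresorcinol is protected with MOMCl/i-Pr2NEt to give 1-bromo-2,4-bis(methoxymethoxy)benzene F1. Treatment with n-BuLi and B(OMe)3 and mild aqueous work-up gives [2,4-bis(methoxymethoxy)phenyl]boronic acid F2. F2 is added to enone 9 with Rh(acac)(C2H4)2 and the antipode of 2,2'-bis(diphenylphosphino)-1,1'-binaphthyl that delivers the aryl group to the Re face (KOH, dioxane/H2O, 60 °C). This gives the (3S)-beta,beta-diaryl ketone F3. HCl in MeOH/THF then removes both MOM groups, and the freed phenol ketone 11 closes and loses water through 12, so the route is rejoined at 13.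

Step 8. Hydroboration of the hindered, aryl-conjugated enol ether may stall, or the C3 borane may be lost by beta-elimination with opening of ring C. The fallback sets out from 13 and replaces hydroboration by epoxidation and ionic hydrogenation. Dimethyldioxirane (acetone/CH2Cl2, −78 °C) should epoxidise the face opposite to the C4 aryl group to give the labile 2,3-epoxide F4. This is reduced in the same flask with Et3SiH/BF3·OEt2. The C2 oxocarbenium ion should take hydride axially, which places the C2 aryl group equatorial and gives the all-equatorial diol, so the route is rejoined at 15.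

Step 4. The crowded aryllithium may be protonated, or may attack a neighbouring benzyl ether (benzylic deprotonation, Wittig rearrangement), faster than it is formylated. The fallback sets out from 4 and avoids any organolithium: palladium-catalysed reductive carbonylation (Pd(OAc)2, di(1-adamantyl)-n-butylphosphine, CO/H2, TMEDA, toluene, 100 °C) should give the aldehyde directly. The route is rejoined at 6 and the fallback makes no new compound (F0).

Further compounds
F1 | step 7 | 1-bromo-2,4-bis(methoxymethoxy)benzene | COCOc1ccc(Br)c(OCOC)c1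
F2 | step 7 | [2,4-bis(methoxymethoxy)phenyl]boronic acid | COCOc1ccc(B(O)O)c(OCOC)c1
F3 | step 7 | (3S)-1-[3,4-bis(benzyloxy)phenyl]-3-[2,4-bis(methoxymethoxy)phenyl]-3-{(2R,3S)-3,5,7-tris(benzyloxy)-2-[4-(benzyloxy)phenyl]chroman-8-yl}propan-1-one | c1ccccc1COc1ccc(cc1)[C@H]1Oc2c([C@@H](CC(=O)c3ccc(OCc4ccccc4)c(OCc4ccccc4)c3)c3ccc(OCOC)cc3OCOC)c(OCc3ccccc3)cc(OCc3ccccc3)c2C[C@@H]1OCc1ccccc1
F4 | step 8 | 2,3-epoxide of 13 with the oxirane oxygen on the face opposite to the C4 aryl group (C4 configured as in 13) | c1ccccc1COc1ccc(cc1)[C@H]1Oc2c([C@@H]3c4ccc(O)cc4O[C@]5(c4ccc(OCc6ccccc6)c(OCc6ccccc6)c4)[C@H]3O5)c(OCc3ccccc3)cc(OCc3ccccc3)c2C[C@@H]1OCc1ccccc1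
F0 | step 4 | none | none
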